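**Plan**
Ocophyllal B is achiral, so no stereocentre has to be set; the transient ones are racemic and are erased.
Numbering: ring A benzo, ring B furan, ring C trimethoxyphenyl. C4 and C7 flank the ring-B bond C3a–C7a, so a short-lived second furan fused across that bond, its oxygen bridging C4 and C7, can serve as diene. Ring A is cut at C4–C5 and C6–C7; methyl propiolate supplies C5, C6 and the formyl carbon, and the bridging oxygen stays on C7.
The diene is made from a furan-fused lactone whose carbonyl carbon is C4. As a silyloxy group this extra oxygen fixes the orientation of the alkyne and the direction of bridge opening; it is removed later through the aryl triflate.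
Ring B is cut at C3–C3a (enolate alkylation) and O1–C2 (Paal–Knorr closure).
Forward order: ring B, lactone ring, ring A (key step), then O7 methylation, C4 deoxygenation and ester-to-aldehyde adjustment.

Key step: step 5

Assumption: 1, 3 and 9 are bought; 2, 4 and 11 are racemic or diastereomeric mixtures whose stereocentres become sp2 carbons before the target.

**Step 1**
Reactants: 1 1-(3,4,5-trimethoxyphenyl)propan-1-one
Product: 2 rac-2-bromo-1-(3,4,5-trimethoxyphenyl)propan-1-one
Conditions: CuBr2 (2 equiv), EtOAc/CHCl3, reflux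
Reagents that add atoms: CuBr2, Br[Cu]Br
Why: Alpha-bromination of an enolisable aryl ketone with CuBr2 should stop at the monobromide and spare the electron-rich ring, because bromine is delivered within the copper enolate; the new stereocentre is racemic and is lost in step 3.

**Step 2**
Reactants: 2 rac-2-bromo-1-(3,4,5-trimethoxyphenyl)propan-1-one; 3 methyl 4,4-dimethoxy-3-oxobutanoate
Product: 4 methyl 2-(2,2-dimethoxyacetyl)-3-methyl-4-oxo-4-(3,4,5-trimethoxyphenyl)butanoate
Conditions: NaH, THF, 0 °C to rt
Reagents that add atoms: none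
Why: The sodium enolate of the beta-keto ester should displace the activated secondary bromide in an SN2 C-alkylation (acetoacetic ester alkylation), giving the 1,4-diketone as a mixture of diastereomers whose two stereocentres both become furan carbons in step 3.

**Step 3**
Reactants: 4 methyl 2-(2,2-dimethoxyacetyl)-3-methyl-4-oxo-4-(3,4,5-trimethoxyphenyl)butanoate
Product: 6 methyl 2-formyl-4-methyl-5-(3,4,5-trimethoxyphenyl)furan-3-carboxylate, via furan dimethyl acetal 5 (not isolated)
Conditions: TsOH·H2O (cat.), toluene, 90 °C; then 1 M HCl, THF, rt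
Reagents that add atoms: water, O
Why: Paal–Knorr furan synthesis, in which the enol oxygen of the acetal-bearing ketone should add to the protonated aryl ketone and dehydration aromatises ring B (O1–C2 bond), after which aqueous acid hydrolyses the furfural-type dimethyl acetal to the aldehyde.

**Step 4**
Reactants: 6 methyl 2-formyl-4-methyl-5-(3,4,5-trimethoxyphenyl)furan-3-carboxylate
Product: 8 3-methyl-2-(3,4,5-trimethoxyphenyl)furo[3,4-b]furan-4(6H)-one, via hydroxymethyl ester 7 (not isolated)
Conditions: NaBH4, MeOH, 0 °C; then TsOH (cat.), toluene, 60 °C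
Reagents that add atoms: none
Why: NaBH4 should reduce the aldehyde but not the conjugated ester, and the furylmethanol then lactonises onto the neighbouring ester under acid (acyl substitution closing a five-membered ring, as in the reduction of 2-formylbenzoates to phthalides).

**Step 5**
Reactants: 8 3-methyl-2-(3,4,5-trimethoxyphenyl)furo[3,4-b]furan-4(6H)-one; 9 methyl propiolate
Product: 13 methyl 4,7-dihydroxy-3-methyl-2-(3,4,5-trimethoxyphenyl)benzofuran-5-carboxylate, via silyloxyfurofuran diene 10 (not isolated), via oxygen-bridged cycloadduct 11 (not isolated), via 4-O-silyl hydroquinone 12 (not isolated)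
Conditions: Me3SiCl, LiN(SiMe3)2, THF, −78 °C; methyl propiolate, −78 °C to rt; then 1 M HCl, THF, rt
Reagents that add atoms: chlorotrimethylsilane, C[Si](C)(C)Cl (its silyl group is carried by 10, 11 and 12 only)
Why: Proposed new method: gamma-deprotonation of lactone 8 at the CH2 group (future C7) with silylation on oxygen should give the silyloxyfuro[3,4-b]furan 10, an ortho-quinoid diene that regains the aromatic sextet of ring B when it adds an alkyne, so the [4+2] cycloaddition with 9 should be fast below room temperature. Ring A closes in this intermolecular Diels–Alder step by forming C6–C7 and C4–C5 at once (or, if the addition is stepwise, by vinylogous Mukaiyama–Michael attack of C7 on the alkyne terminus followed by closure of the allenoate carbon onto the C4 oxocarbenium ion, which gives the same bonds). The orientation is the selectivity that matters: the diene C4=C3a–C7a=C7 carries the silyloxy group on C4 and the ring-B oxygen O1 on C7a, the donor pattern of a 1-alkoxy-3-silyloxybutadiene, so both donors make C7 the nucleophilic end, C7 bonds to the unsubstituted alkyne carbon and the ester lands on C5. Bridged ketal 11 can then open productively only by ionisation of the C4–O bond, assisted by the silyloxy group, which leaves the bridging oxygen on C7; loss of the C7 proton aromatises ring A to 12 and dilute acid removes the silyl group to give 13. The two bridgehead stereocentres of racemic 11 disappear on aromatisation, so no stereocontrol is needed. The closest known reaction type is the Diels–Alder addition of 2-silyloxyfurans and of 1-silyloxyisobenzofurans (made from phthalides) to alkynes with opening of the bridged ketal to hydroquinone monoethers; a silyloxyfuran fused to a second furan has not been used in this way.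

**Step 6**
Reactants: 13 methyl 4,7-dihydroxy-3-methyl-2-(3,4,5-trimethoxyphenyl)benzofuran-5-carboxylate
Product: 14 methyl 4-hydroxy-7-methoxy-3-methyl-2-(3,4,5-trimethoxyphenyl)benzofuran-5-carboxylate
Conditions: MeI (1.1 equiv), K2CO3 (1.2 equiv), acetone, rt, under argon
Reagents that add atoms: iodomethane, CI
Why: Williamson ether synthesis, in which the O4–H is tied up in a hydrogen bond to the C5 ester carbonyl and shielded by the peri methyl on C3, so one equivalent of base and iodomethane should methylate O7 only, as in the 5-O-alkylation of 2,5-dihydroxybenzoates.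

**Step 7**
Reactants: 14 methyl 4-hydroxy-7-methoxy-3-methyl-2-(3,4,5-trimethoxyphenyl)benzofuran-5-carboxylate
Product: 15 methyl 7-methoxy-3-methyl-4-(trifluoromethylsulfonyloxy)-2-(3,4,5-trimethoxyphenyl)benzofuran-5-carboxylate
Conditions: Tf2O, pyridine, CH2Cl2, 0 °C to rt
Reagents that add atoms: trifluoromethanesulfonic anhydride, O=S(=O)(OS(=O)(=O)C(F)(F)F)C(F)(F)F
Why: O-Sulfonylation of the remaining phenol with triflic anhydride and pyridine should turn O4 into a leaving group for palladium chemistry.

**Step 8**
Reactants: 15 methyl 7-methoxy-3-methyl-4-(trifluoromethylsulfonyloxy)-2-(3,4,5-trimethoxyphenyl)benzofuran-5-carboxylate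
Product: 16 methyl 7-methoxy-3-methyl-2-(3,4,5-trimethoxyphenyl)benzofuran-5-carboxylate
Conditions: Pd(OAc)2 (cat.), Ph2P(CH2)3PPh2 (cat.), HCO2H, Et3N, DMF, 70 °C
Reagents that add atoms: none
Why: Palladium-catalysed reductive cleavage of an aryl triflate, in which oxidative addition of C4–OTf to zerovalent palladium, exchange of triflate for formate, loss of CO2 and reductive elimination should form the C4–H bond while ester, aryl ethers and benzofuran stay untouched.

**Step 9**
Reactants: 16 methyl 7-methoxy-3-methyl-2-(3,4,5-trimethoxyphenyl)benzofuran-5-carboxylate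
Product: 17 [7-methoxy-3-methyl-2-(3,4,5-trimethoxyphenyl)benzofuran-5-yl]methanol
Conditions: i-Bu2AlH (2.5 equiv), CH2Cl2, −78 °C to 0 °C
Reagents that add atoms: none
Why: Hydride reduction of the aryl ester with excess i-Bu2AlH should give the benzylic alcohol through the aldehyde stage without touching the benzofuran.

**Step 10**
Reactants: 17 [7-methoxy-3-methyl-2-(3,4,5-trimethoxyphenyl)benzofuran-5-yl]methanol
Product: 18 Ocophyllal B
Conditions: activated MnO2, CH2Cl2, rt
Reagents that add atoms: none
Why: Selective oxidation of a benzylic alcohol on activated MnO2 should stop at the aldehyde.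

**Compound list**
1 | 1-(3,4,5-trimethoxyphenyl)propan-1-one | CCC(=O)c1cc(OC)c(OC)c(OC)c1 | starting material
2 | rac-2-bromo-1-(3,4,5-trimethoxyphenyl)propan-1-one | CC(Br)C(=O)c1cc(OC)c(OC)c(OC)c1 | intermediate
3 | methyl 4,4-dimethoxy-3-oxobutanoate | COC(OC)C(=O)CC(=O)OC | starting material
4 | methyl 2-(2,2-dimethoxyacetyl)-3-methyl-4-oxo-4-(3,4,5-trimethoxyphenyl)butanoate (mixture of racemic diastereomers) | COC(=O)C(C(=O)C(OC)OC)C(C)C(=O)c1cc(OC)c(OC)c(OC)c1 | intermediate
5 | methyl 2-(dimethoxymethyl)-4-methyl-5-(3,4,5-trimethoxyphenyl)furan-3-carboxylate | COC(OC)c1oc(-c2cc(OC)c(OC)c(OC)c2)c(C)c1C(=O)OC | intermediate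
6 | methyl 2-formyl-4-methyl-5-(3,4,5-trimethoxyphenyl)furan-3-carboxylate | COC(=O)c1c(C=O)oc(-c2cc(OC)c(OC)c(OC)c2)c1C | intermediate
7 | methyl 2-(hydroxymethyl)-4-methyl-5-(3,4,5-trimethoxyphenyl)furan-3-carboxylate | COC(=O)c1c(CO)oc(-c2cc(OC)c(OC)c(OC)c2)c1C | intermediate
8 | 3-methyl-2-(3,4,5-trimethoxyphenyl)furo[3,4-b]furan-4(6H)-one | Cc1c(-c2cc(OC)c(OC)c(OC)c2)oc2c1C(=O)OC2 | intermediate
9 | methyl propiolate | C#CC(=O)OC | starting material
10 | 3-methyl-2-(3,4,5-trimethoxyphenyl)-4-(trimethylsilyloxy)furo[3,4-b]furan | CC1=C(c2cc(OC)c(OC)c(OC)c2)OC2=COC(O[Si](C)(C)C)=C12 | intermediate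
11 | methyl rac-3-methyl-2-(3,4,5-trimethoxyphenyl)-4-(trimethylsilyloxy)-4,7-dihydro-4,7-epoxybenzofuran-5-carboxylate (racemic, one enantiomer drawn) | COC(=O)C1=C[C@H]2O[C@]1(O[Si](C)(C)C)c1c2oc(-c2cc(OC)c(OC)c(OC)c2)c1C | intermediate
12 | methyl 7-hydroxy-3-methyl-2-(3,4,5-trimethoxyphenyl)-4-(trimethylsilyloxy)benzofuran-5-carboxylate | COC(=O)c1cc(O)c2oc(-c3cc(OC)c(OC)c(OC)c3)c(C)c2c1O[Si](C)(C)C | intermediate
13 | methyl 4,7-dihydroxy-3-methyl-2-(3,4,5-trimethoxyphenyl)benzofuran-5-carboxylate | COC(=O)c1cc(O)c2oc(-c3cc(OC)c(OC)c(OC)c3)c(C)c2c1O | intermediate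
14 | methyl 4-hydroxy-7-methoxy-3-methyl-2-(3,4,5-trimethoxyphenyl)benzofuran-5-carboxylate | COC(=O)c1cc(OC)c2oc(-c3cc(OC)c(OC)c(OC)c3)c(C)c2c1O | intermediate
15 | methyl 7-methoxy-3-methyl-4-(trifluoromethylsulfonyloxy)-2-(3,4,5-trimethoxyphenyl)benzofuran-5-carboxylate | COC(=O)c1cc(OC)c2oc(-c3cc(OC)c(OC)c(OC)c3)c(C)c2c1OS(=O)(=O)C(F)(F)F | intermediate
16 | methyl 7-methoxy-3-methyl-2-(3,4,5-trimethoxyphenyl)benzofuran-5-carboxylate | COC(=O)c1cc(OC)c2oc(-c3cc(OC)c(OC)c(OC)c3)c(C)c2c1 | intermediate
17 | [7-methoxy-3-methyl-2-(3,4,5-trimethoxyphenyl)benzofuran-5-yl]methanol | OCc1cc(OC)c2oc(-c3cc(OC)c(OC)c(OC)c3)c(C)c2c1 | intermediate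
18 | Ocophyllal B, 7-methoxy-3-methyl-2-(3,4,5-trimethoxyphenyl)benzofuran-5-carbaldehyde | COc1cc(-c2oc3c(OC)cc(C=O)cc3c2C)cc(OC)c1OC | target

Total step count: 10. Longest linear sequence: 10 steps, from 1.

**Steps most likely to fail**

Step 5 (bears the label). The electron-rich diene may be consumed by dimerisation or reprotonation before it meets the alkyne, or the addition may stop after the first bond (Michael addition at C7 without closure at C4). The fallback is a Hauser–Kraus annulation, which makes the same two ring-A bonds by known anionic steps. It sets out from 6: saponification (LiOH, THF/H2O) should give 2-formyl-4-methyl-5-(3,4,5-trimethoxyphenyl)furan-3-carboxylic acid F1, in equilibrium with its hydroxy lactone. PhSO2Na in acetic acid at 80 °C should convert this into rac-3-methyl-6-(phenylsulfonyl)-2-(3,4,5-trimethoxyphenyl)furo[3,4-b]furan-4(6H)-one F2. Deprotonation of the sulfone (LiOC(CH3)3, THF, −78 °C) and addition of methyl acrylate should then give, by Michael addition (C6–C7), Dieckmann-type attack on the lactone carbonyl (C4–C5), loss of benzenesulfinate and tautomerisation, the hydroquinone 13, where the route is rejoined.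

Step 6. The two phenols may not be told apart well enough, so that both oxygens are methylated, and the hydroquinone may be oxidised by air to the quinone under basic conditions. The fallback sets out from 13: exhaustive methylation (excess MeI, K2CO3, DMF, argon) should give methyl 4,7-dimethoxy-3-methyl-2-(3,4,5-trimethoxyphenyl)benzofuran-5-carboxylate F3. BCl3 in CH2Cl2 at −78 °C, which cleaves a methoxy group ortho to a carbonyl group through a six-membered boron chelate, should then free O4 alone and return 14.

Step 3. The keto acetal may hydrolyse before the ring closes, and the exposed 1,2-dicarbonyl unit may then be destroyed under the acidic conditions. The fallback builds ring B without the acetal and sets out from 2. Alkylation of the sodium enolate of ethyl formylacetate F4 (made from ethyl acetate, ethyl formate and NaH) should give ethyl 2-formyl-3-methyl-4-oxo-4-(3,4,5-trimethoxyphenyl)butanoate F5. Acid closure (TsOH, toluene) should give ethyl 4-methyl-5-(3,4,5-trimethoxyphenyl)furan-3-carboxylate F6. Ester-directed magnesiation of the only free furan position with (2,2,6,6-tetramethylpiperidin-1-yl)MgCl·LiCl and a DMF quench should give ethyl 2-formyl-4-methyl-5-(3,4,5-trimethoxyphenyl)furan-3-carboxylate F7. NaBH4 reduction to ethyl 2-(hydroxymethyl)-4-methyl-5-(3,4,5-trimethoxyphenyl)furan-3-carboxylate F8 and acid lactonisation return 8.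

**Further compounds**
F1 | step 5 | 2-formyl-4-methyl-5-(3,4,5-trimethoxyphenyl)furan-3-carboxylic acid | O=Cc1oc(-c2cc(OC)c(OC)c(OC)c2)c(C)c1C(=O)O
F2 | step 5 | rac-3-methyl-6-(phenylsulfonyl)-2-(3,4,5-trimethoxyphenyl)furo[3,4-b]furan-4(6H)-one | Cc1c(-c2cc(OC)c(OC)c(OC)c2)oc2c1C(=O)OC2S(=O)(=O)c1ccccc1
F3 | step 6 | methyl 4,7-dimethoxy-3-methyl-2-(3,4,5-trimethoxyphenyl)benzofuran-5-carboxylate | COC(=O)c1cc(OC)c2oc(-c3cc(OC)c(OC)c(OC)c3)c(C)c2c1OC
F4 | step 3 | sodium enolate of ethyl formylacetate | [Na+].[O-]C=CC(=O)OCC
F5 | step 3 | ethyl 2-formyl-3-methyl-4-oxo-4-(3,4,5-trimethoxyphenyl)butanoate | CCOC(=O)C(C=O)C(C)C(=O)c1cc(OC)c(OC)c(OC)c1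
F6 | step 3 | ethyl 4-methyl-5-(3,4,5-trimethoxyphenyl)furan-3-carboxylate | CCOC(=O)c1coc(-c2cc(OC)c(OC)c(OC)c2)c1C
F7 | step 3 | ethyl 2-formyl-4-methyl-5-(3,4,5-trimethoxyphenyl)furan-3-carboxylate | CCOC(=O)c1c(C=O)oc(-c2cc(OC)c(OC)c(OC)c2)c1C
F8 | step 3 | ethyl 2-(hydroxymethyl)-4-methyl-5-(3,4,5-trimethoxyphenyl)furan-3-carboxylate | CCOC(=O)c1c(CO)oc(-c2cc(OC)c(OC)c(OC)c2)c1C
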